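**Retrosynthetic overview**
- The acylphloroglucinol A ring is opened at its C5–C6 bond (Claisen retron), leading back to a 2‑pyranone that carries the complete 3‑arylpropanoyl side chain.
- That keto pyranone is disconnected at the CH2–C(=O) bond into a dihydropyran‑fused 4‑alkoxy‑6‑methyl‑2‑pyranone and methyl 3‑(4‑hydroxy‑3‑prenylphenyl)propanoate (from methyl phloretate and prenyl bromide).
- The bicyclic pyrano[4,3‑b]pyranone comes from an acyclic 2‑prenyl‑3,5‑dioxohexanoate by one acid cascade that closes the dihydropyran (C–O) and the pyranone (lactone) rings.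
- The diketo ester comes from methyl acetoacetate, prenyl bromide and an acetyl Weinreb amide.
- Ring order: dihydropyran and pyranone together, then the benzene A ring at the expense of the pyranone; the B ring is bought.

Assumption: the SMILES has no stereocentre and no stereogenic double bond, so the target is achiral and no asymmetric step is needed.

**Route**

Step 1
Reactants: 1 methyl acetoacetate; 2 prenyl bromide (1‑bromo‑3‑methylbut‑2‑ene)
Product: 3 methyl 2‑acetyl‑5‑methylhex‑4‑enoate (racemic)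
Conditions: NaH (1.0 equiv), THF, 0 °C → rt; 1 in excess (1.3 equiv)
Reagents that add atoms: none
Why: Acetoacetic ester alkylation (SN2 C‑alkylation of the sodium enolate by a primary allylic bromide), with excess 1 suppressing dialkylation; the new stereocentre is racemic and is erased in step 3.

Step 2
Reactants: 3 methyl 2‑acetyl‑5‑methylhex‑4‑enoate; 4 N‑methoxy‑N‑methylacetamide
Product: 5 methyl 2‑(3‑methylbut‑2‑en‑1‑yl)‑3,5‑dioxohexanoate (racemic, largely enolised)
Conditions: LDA (2.2 equiv), THF, −78 → 0 °C; then 4, −78 → 0 °C; 1 M HCl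
Reagents that add atoms: none
Why: γ‑Acylation of a β‑keto ester dianion (Weiler dianion), which reacts at its more basic γ‑carbon, while the Weinreb amide holds the chelated tetrahedral adduct until acidic work‑up so the diketone is never exposed to base.

Step 3
Reactants: 5 methyl 2‑(3‑methylbut‑2‑en‑1‑yl)‑3,5‑dioxohexanoate
Product: 7 2,2,7‑trimethyl‑3,4‑dihydro‑2H,5H‑pyrano[4,3‑b]pyran‑5‑one, via dihydropyran keto ester 6 (not isolated)
Conditions: TfOH (10 mol %), PhCl, 0 °C → rt; then 110 °C, 4 Å MS (−MeOH)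
Reagents that add atoms: none
Why: Proposed new method: Markovnikov protonation of the prenyl alkene gives a tertiary cation that is captured by the C3 enol oxygen to form dihydropyran 6 (closest known: Brønsted‑acid hydroalkoxylation of 2‑prenyl‑1,3‑dicarbonyls to 2,2‑dimethyldihydropyrans), and on heating the enol of the side‑chain ketone lactonises onto the cis‑held ester with loss of MeOH to give the 2‑pyranone (closest known: enol lactonisation of δ‑keto‑β‑alkoxyacrylates to 4‑alkoxy‑2‑pyranones), so both rings close in one flask and the ether oxygen is fixed on the carbon that becomes C8a.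

Step 4
Reactants: 8 methyl 3‑(4‑hydroxyphenyl)propanoate; 2 prenyl bromide
Product: 9 methyl 3‑[4‑hydroxy‑3‑(3‑methylbut‑2‑en‑1‑yl)phenyl]propanoate
Conditions: NaH (1.05 equiv), PhMe, 0 °C → rt; then 2 (1.0 equiv), rt
Reagents that add atoms: none
Why: Ortho C‑alkylation of a phenoxide: in a non‑polar solvent the tight sodium phenoxide ion pair is alkylated mainly at the ortho carbon, the para position is blocked, and the O‑prenyl ether and di‑ortho product are separable by‑products.

Step 5
Reactants: 7 2,2,7‑trimethyl‑3,4‑dihydro‑2H,5H‑pyrano[4,3‑b]pyran‑5‑one; 9 methyl 3‑[4‑hydroxy‑3‑(3‑methylbut‑2‑en‑1‑yl)phenyl]propanoate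
Product: 10 7‑{4‑[4‑hydroxy‑3‑(3‑methylbut‑2‑en‑1‑yl)phenyl]‑2‑oxobutyl}‑2,2‑dimethyl‑3,4‑dihydro‑2H,5H‑pyrano[4,3‑b]pyran‑5‑one
Conditions: 7 (2.2 equiv), LDA (2.2 equiv), THF, −78 °C; then 9 (1.0 equiv, pre‑treated with LiHMDS 1.0 equiv), −78 → 0 °C; 1 M HCl, 0 °C; excess 7 recovered
Reagents that add atoms: none
Why: Crossed Claisen acylation of the vinylogously acidic 7‑methyl group (as in 4‑methoxy‑6‑methyl‑2‑pyranone) by the methyl ester, with the second equivalent of pyranone anion deprotonating the more acidic β‑keto pyranone product and driving the reaction.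

Step 6
Reactants: 10 7‑{4‑[4‑hydroxy‑3‑(3‑methylbut‑2‑en‑1‑yl)phenyl]‑2‑oxobutyl}‑2,2‑dimethyl‑3,4‑dihydro‑2H,5H‑pyrano[4,3‑b]pyran‑5‑one
Product: 12 1‑(5,7‑dihydroxy‑2,2‑dimethyl‑3,4‑dihydro‑2H‑chromen‑6‑yl)‑3‑[4‑hydroxy‑3‑(3‑methylbut‑2‑en‑1‑yl)phenyl]propan‑1‑one, via ring-opened diketo ester 11 (not isolated)
Conditions: Mg(OMe)2 (5 equiv), MeOH, reflux; then 1 M HCl, 0 °C
Reagents that add atoms: none
Why: Proposed new method: methoxide opens the lactone to the Z‑β‑alkoxyacrylate ester 11, whose Mg‑chelated 1,3‑diketonate carbon attacks the ester in a six‑ring Claisen (Dieckmann‑type) condensation, and the triketone tautomerises irreversibly to the acylphloroglucinol; the aldol mode is blocked because C4a is fully substituted, the chroman oxygen is already locked para to the acyl group, and the closest known reaction is the Harris‑type Mg(OMe)2 cyclisation of 6‑(2‑oxoalkyl)‑4‑hydroxy‑2‑pyranones (3,5,7‑triketo esters) to acylphloroglucinols.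

**Compound list**

1 | methyl acetoacetate (methyl 3‑oxobutanoate) | COC(=O)CC(C)=O | starting material
2 | prenyl bromide (1‑bromo‑3‑methylbut‑2‑ene) | CC(C)=CCBr | starting material
3 | methyl 2‑acetyl‑5‑methylhex‑4‑enoate (racemic) | COC(=O)C(CC=C(C)C)C(C)=O | intermediate
4 | N‑methoxy‑N‑methylacetamide | CC(=O)N(C)OC | starting material
5 | methyl 2‑(3‑methylbut‑2‑en‑1‑yl)‑3,5‑dioxohexanoate (racemic) | COC(=O)C(CC=C(C)C)C(=O)CC(C)=O | intermediate
6 | methyl 2,2‑dimethyl‑6‑(2‑oxopropyl)‑3,4‑dihydro‑2H‑pyran‑5‑carboxylate (not isolated) | COC(=O)C1=C(CC(C)=O)OC(C)(C)CC1 | intermediate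
7 | 2,2,7‑trimethyl‑3,4‑dihydro‑2H,5H‑pyrano[4,3‑b]pyran‑5‑one | CC1=CC2=C(CCC(C)(C)O2)C(=O)O1 | intermediate
8 | methyl 3‑(4‑hydroxyphenyl)propanoate | COC(=O)CCc1ccc(O)cc1 | starting material
9 | methyl 3‑[4‑hydroxy‑3‑(3‑methylbut‑2‑en‑1‑yl)phenyl]propanoate | COC(=O)CCc1ccc(O)c(CC=C(C)C)c1 | intermediate
10 | 7‑{4‑[4‑hydroxy‑3‑(3‑methylbut‑2‑en‑1‑yl)phenyl]‑2‑oxobutyl}‑2,2‑dimethyl‑3,4‑dihydro‑2H,5H‑pyrano[4,3‑b]pyran‑5‑one | O=C(CCc1ccc(O)c(CC=C(C)C)c1)CC1=CC2=C(CCC(C)(C)O2)C(=O)O1 | intermediate
11 | methyl 6‑{6‑[4‑hydroxy‑3‑(3‑methylbut‑2‑en‑1‑yl)phenyl]‑2,4‑dioxohexyl}‑2,2‑dimethyl‑3,4‑dihydro‑2H‑pyran‑5‑carboxylate (not isolated) | COC(=O)C1=C(CC(=O)CC(=O)CCc2ccc(O)c(CC=C(C)C)c2)OC(C)(C)CC1 | intermediate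
12 | 1‑(5,7‑dihydroxy‑2,2‑dimethyl‑3,4‑dihydro‑2H‑chromen‑6‑yl)‑3‑[4‑hydroxy‑3‑(3‑methylbut‑2‑en‑1‑yl)phenyl]propan‑1‑one (achiral) | CC(C)=CCc1cc(CCC(=O)c2c(O)cc3c(c2O)CCC(C)(C)O3)ccc1O | target

**Step count**
- Total steps: 6.
- Longest linear sequence: 5 (1 → 3 → 5 → 7 → 10 → 12).

**Steps most likely to fail, with fallbacks**

Step 6 (pyranone to acylphloroglucinol on an O‑alkylated pyranone). The lactone may resist methoxide opening, or the vinylogous‑carbonate ester may be too weak an electrophile, so that diketone cleavage competes. The fallback sets out from 5 and comes back to the route at 12. The acid treatment of 5 is stopped at room temperature and the dihydropyran keto ester 6 is isolated. Its dianion (LDA, 2.2 equiv, THF, −78 °C; terminal methyl carbanion) is acylated with the lithium phenoxide of 9 to give the open diketo ester 11 as an isolated compound. The ring is then closed on this pre‑opened substrate under aprotic conditions (LiHMDS, 3.5 equiv, THF, 0 °C → reflux) to give 12, so no lactone opening is needed. This fallback makes no new compound (F0).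

Step 3 (double ring closure). The tertiary cation could instead be trapped by the diketone carbon C4 to give a cyclohexanone. If lactonisation runs ahead of etherification, the lactone carbonyl oxygen could close the ring and give the isomeric 2‑alkoxy‑4‑pyranone. The fallback sets out from 3 and comes back at 7, closing the rings one at a time. Treating 3 with TfOH (cat.) in CH2Cl2 at rt gives methyl 2,2,6‑trimethyl‑3,4‑dihydro‑2H‑pyran‑5‑carboxylate F1, where only one enol oxygen and no carbon nucleophile can reach the cation. γ‑Lithiation of the 6‑methyl group (LDA, THF, −78 °C) and acetylation with 4 gives 6, which is isolated. Separate lactonisation (DBU cat., PhMe, reflux, −MeOH) gives 7.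

Step 5 (acylation of the pyranone anion by an enolisable ester that carries a phenoxide). Proton transfer or low conversion is possible. The fallback sets out from 9 and comes back at 10, replacing the Claisen acylation by aldol addition and oxidation. Reduction of 9 with DIBAL‑H (2.1 equiv, CH2Cl2, −78 °C) gives 3‑[4‑hydroxy‑3‑(3‑methylbut‑2‑en‑1‑yl)phenyl]propanal F2. Addition of the lithium anion of 7 (THF, −78 °C) gives 7‑{2‑hydroxy‑4‑[4‑hydroxy‑3‑(3‑methylbut‑2‑en‑1‑yl)phenyl]butyl}‑2,2‑dimethyl‑3,4‑dihydro‑2H,5H‑pyrano[4,3‑b]pyran‑5‑one F3 (racemic). Parikh–Doering oxidation (SO3·pyridine, DMSO, i‑Pr2NEt, 0 °C), which tolerates the phenol and the prenyl group, gives 10.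

**Further compounds**

F0 | step 6 | none | none
F1 | step 3 | methyl 2,2,6‑trimethyl‑3,4‑dihydro‑2H‑pyran‑5‑carboxylate | COC(=O)C1=C(C)OC(C)(C)CC1
F2 | step 5 | 3‑[4‑hydroxy‑3‑(3‑methylbut‑2‑en‑1‑yl)phenyl]propanal | O=CCCc1ccc(O)c(CC=C(C)C)c1
F3 | step 5 | 7‑{2‑hydroxy‑4‑[4‑hydroxy‑3‑(3‑methylbut‑2‑en‑1‑yl)phenyl]butyl}‑2,2‑dimethyl‑3,4‑dihydro‑2H,5H‑pyrano[4,3‑b]pyran‑5‑one (racemic) | OC(CCc1ccc(O)c(CC=C(C)C)c1)CC1=CC2=C(CCC(C)(C)O2)C(=O)O1
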